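# Proposed synthesis of (5S,9R,10S,13S)-15-acetoxylabd-7-en-17-oic acid (35)

Labdane numbering of the target is used for every ring-B and decalin intermediate. β is the face of ring B that carries C11 and, later, the C10 methyl group; α is the opposite face.

## The problem

Compound 35 is a labdane: a trans-fused decalin (ring A = C1–C5 and C10, ring B = C5–C10) with a gem-dimethyl group at C4, an angular methyl group on the quaternary carbon C10, a C7=C8 double bond carrying the C17 carboxylic acid, and at C9 a five-carbon chain (C11–C15) with a methyl-bearing centre at C13 and a primary acetate at C15. The two rings share the C5–C10 bond, and C10 is the most congested atom: quaternary, flanked by the tertiary centres C9 and C5, and 1,3-related to C4. Of the four stereocentres, C9, C10 and C5 are contiguous, so C9 can direct the making of C10 and the pair can fix C5 if C5 is left epimerisable. C13 lies four bonds from the ring and must arrive with its own chirality. Several functions are fragile: the acetate cannot outlive hydrolysis of a C17 ester and must be installed last; a free C11 hydroxyl next to a C17 ester can close to a γ-lactone; and once the C7=C8 enoate exists, C9 is allylic, so a C11 aldehyde at that stage would epimerise or slip into conjugation. The feature that opens the molecule is the 1,3-relation of C6 and C10 in ring B: with a carbonyl at C6 and an alkene at C5=C10, C10 is the β-carbon of a cyclohexenone that already carries C9 and C8 with their appendages, so the quaternary centre can be made by conjugate addition under the control of C9. The resulting enolate is fixed at C5–C6, where ring A must be closed onto C4, and the C6 oxygen that remains is the handle for the C7=C8 unsaturation.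

## Retrosynthesis

**Acetate, acid and alkene position (35 ⇒ 34 ⇒ 33 ⇒ 32).** No skeletal bond is cut. The acetyl C–O bond goes first, because no C17 ester can be hydrolysed beside the acetate; hydroxy acid 34 comes from diester 33 by one saponification that frees C17 and C15 together. Ester 33 is the conjugated isomer of the β,γ-unsaturated ester 32. Placing the alkene at C6=C7 in 32 is preferred to dehydrogenating a saturated ester, which would have to choose between the C7 and C9 hydrogens; the dienolate of 32 can only return to C6=C7 or move on to C7=C8. The forward steps must move the alkene without touching C9 and hydrolyse a hindered ester.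

**C6 oxygen (32 ⇒ 31 ⇒ 29).** The C6=C7 alkene is traced to enol triflate 31 and to ketone 29. This restores the C6 carbonyl that the conjugate addition needs and uses it to place the alkene regiospecifically. The forward reaction must enolise 29 towards C7 and not towards C5.

**C11=C12, the side chain (29 ⇒ 28 ⇒ 22 + 26).** The chain is cut as a Wittig bond between aldehyde 22 and phosphonium salt 26, which comes from the chiral-pool diol 23 through pivalate 24 and iodide 25. Cutting C9–C11 instead would make the hindered C9, next to quaternary C10, a reaction centre; cutting C12–C13 would break next to the C13 stereocentre. The cut is placed at the ketone stage because 22 has no ring alkene, so hydrogenation of 28 needs no selectivity and C9 is not yet allylic. Aldehyde 22 comes from alcohol 21 and silyl ether 20. Five carbons and one stereocentre are removed; the forward step must olefinate a hindered, enolisable aldehyde beside a ketone.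

**C4–C5, ring A (20 ⇒ 19 ⇒ 17 ⇒ 15).** Ring A is opened between the enol carbon C5 and the tertiary carbon C4, the only bond of ring A whose two ends are a natural nucleophile and a natural cation once C1–C10 is reserved for the next cut. The precursor is monocyclic and carries the C3=C4 alkene.
- The cation at C4 must be made without attacking the enol. A proton or any other electrophile would attack the electron-rich silyl enol ether of 15 before the alkene, with loss of the enol or closure of the alkene onto C6.
- The silyl group of 15 is therefore exchanged for a diethyl phosphate (17), which is inert to electrophiles but still captures a cation, and the alkene is activated with Hg(OCOCF3)2.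
- The tether sits on the α face of C10 and can reach only the α face of C5, so the cis-fused ketone 19 is expected first. C5 is α to the ketone, and base should convert 19 into the trans-fused 20.

**C1–C10, the quaternary centre (15 ⇒ 11 + 13 + 14).** The chain C1–C4 is removed as the homoprenyl Grignard reagent 13 (from bromide 12), with chlorotrimethylsilane 14 as the enolate trap. This leaves enone 11, which holds only the C8 and C9 centres. The cut is preferred to making C10 by alkylation, because the conjugate addition produces the C5–C6 enol derivative regiospecifically. The forward step must add to a β,β-disubstituted enone on the face anti to the C9 substituent.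

**C7–C8 and C9–C10, ring B (11 ⇒ 10 ⇒ 9 ⇒ 8 ⇒ 2 + 7).** Enone 11 is the Saegusa–Ito product of silyl enol ether 10, which comes through alcohol 9 from cycloadduct 8. Adduct 8 is cut by a Diels–Alder disconnection into silyloxydiene 2 (from enone 1) and the fumaroyl imide 7 (from monomethyl fumarate 3 and oxazolidinone 4).
- The fumarate brings C17 at the carboxyl oxidation level and C11 as a separately addressable acyl group.
- The E geometry gives the trans C8/C9 relation; the auxiliary gives the absolute configuration.
- The diene oxygen ends at C6, where the later steps need it.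

## Roads not taken

**Alternative 1:** Intramolecular Diels–Alder closing both rings.
- **Cut:** C5–C10 and C8–C9, which opens both rings and leads to the acyclic trienal A1, a C5–C8 diene and a C9=C10 enal joined by the C1–C4 tether.
- **Forward key step:** a chiral oxazaborolidinium Lewis acid on the aldehyde would induce an endo cycloaddition to the trans-fused octalin aldehyde A2, setting C5, C8, C9 and C10 at once.
- **Merits:** two rings and all ring stereocentres in one catalytic asymmetric step from an achiral chain; C11 is already an aldehyde.
- **Weak points:** the dienophile carbon C10 is β,β-disubstituted, a poor partner even when activated. The new C5–C10 bond joins a quaternary carbon to a carbon next to the gem-dimethyl C4. The trans fusion depends on one tether conformation that the 4,4-disubstitution disturbs. A2 still has the alkene at C6=C7 and C17 at the alcohol level, so an oxidation and an alkene shift remain while the epimerisable C9 aldehyde is exposed.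
- **Comparison:** if the cycloaddition works, this road is clearly shorter and uses catalytic rather than stoichiometric chirality. The chosen plan offers electronically matched partners in each bond-forming step (chelated imide with silyloxydiene, enone with organocopper, tertiary cation with enol derivative) and a C5 centre that can be corrected by equilibration; a wrong ring fusion in A2 is final.

**Alternative 2:** Orthoester Claisen rearrangement at C9.
- **Cut:** the C9–C11 bond; ester A4 is traced to the bicyclic 7β-allylic alcohol A3.
- **Forward key step:** heating A3 with an orthoacetate and a weak acid forms a ketene acetal that rearranges [3,3], delivering the acetate arm to the β face of C9 and moving the alkene to C7=C8.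
- **Merits:** chirality transfer through a cyclic transition state is dependable; the alkene ends where the target has it; C5 and C10 are already set in A3.
- **Weak points:** C17 in A4 is a methyl group, so the acid requires a late allylic oxidation that must distinguish the vinylic methyl from C6 and C9. The new bond forms syn to the axial C10 methyl, next to the quaternary centre. Only two chain carbons arrive, so C12–C15 and C13 still need a chiral fragment.
- **Comparison:** this road is better in setting C9 by an intramolecular transfer, where the chosen plan relies on an intermolecular face selection, and in needing no steps to position the alkene, where the chosen plan spends three. The chosen plan has C17 at the carboxyl level from its first C–C bond formation and needs no late C–H oxidation.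

**Alternative 3:** Ireland–Claisen union at C9–C10.
- **Cut:** the C9–C10 bond; acid A6 is traced to the allylic ester A5, which joins a trimethylcyclohexenylmethyl unit (ring A) to a heptanoate already carrying C13.
- **Forward key step:** enolisation with a chiral boron bromide gives a boron ketene acetal whose [3,3] shift forms C9–C10, creating both centres and moving the ring alkene to an exocyclic methylene at C5.
- **Merits:** the most convergent plan; ring A, the whole side chain and C13 meet in one step, and A6 lies only a few steps from simple materials.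
- **Weak points:** both new centres depend on reagent control in a rearrangement onto a tetrasubstituted alkene carbon. Ring B does not yet exist in A6: C7 and C17 must be inserted between the carboxyl carbon C8 and the methylene carbon C6. C5 is still sp2 and must be set late, controlled only by C10.
- **Comparison:** this road is better in convergence and in the early arrival of C13; the chosen plan attaches the chain only at step 17. The chosen plan has every ring-B carbon in place before C10 is made and sets C10 by substrate control from the adjacent C9.

Key step: step 8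

## Route

Assumption: (R)-2-methylbutane-1,4-diol 23 is taken as a commercial chiral-pool diol, and the trans-fused 6-ketone 20 is taken to be the more stable C5 epimer, since the cis isomer must place the quaternary C4 axial on ring B.

Step 1
Reactants: 1 (E)-pent-3-en-2-one
Product: 2 (E)-2-(tert-butyldimethylsilyloxy)penta-1,3-diene
Conditions: TBSOTf (1.1 equiv), Et3N (1.5 equiv), Et2O, 0 °C
Reagents that add atoms: tert-butyldimethylsilyl trifluoromethanesulfonate, CC(C)(C)[Si](C)(C)OS(=O)(=O)C(F)(F)F
Why: Soft enolisation with O-silylation (silyl dienol ether formation): the silyl triflate activates the carbonyl and Et3N removes a proton from the α' methyl group, which should give the cross-conjugated 2-silyloxydiene with the E alkene untouched.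

Step 2
Reactants: 3 monomethyl fumarate; 4 (R)-4-benzyloxazolidin-2-one
Product: 7 methyl (E)-4-[(4R)-4-benzyl-2-oxooxazolidin-3-yl]-4-oxobut-2-enoate, via methyl fumaroyl chloride 5 (not isolated), via N-lithio oxazolidinone 6 (not isolated)
Conditions: 3, (COCl)2, DMF (cat.), CH2Cl2, 0→23 °C, concentrate; 4, n-BuLi, THF, −78 °C; then 5, −78→0 °C
Reagents that add atoms: none
Why: N-Acylation of a lithiated oxazolidinone by an acid chloride made with oxalyl chloride; neither the E alkene nor the auxiliary centre takes part.

Step 3
Reactants: 2 (E)-2-(tert-butyldimethylsilyloxy)penta-1,3-diene; 7 fumaroyl imide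
Product: 8 methyl 2-[(4R)-4-benzyl-2-oxooxazolidine-3-carbonyl]-5-(tert-butyldimethylsilyloxy)-3-methylcyclohex-4-ene-1-carboxylate (8α-CO2Me; 9β-acyl; 10β-Me)
Conditions: Et2AlCl (1.4 equiv), CH2Cl2, −78 °C; cold aq. NaHCO3
Reagents that add atoms: none
Why: Auxiliary-controlled, Lewis-acid-promoted Diels–Alder reaction: Et2AlCl chelates both imide carbonyls, the s-cis enoyl unit is shielded on one face by the benzyl group and the diene adds to the other, which sets C9 and, through the E fumarate, the trans C8 centre. The nucleophilic CH2 terminus of the diene bonds to the carbon β to the imide (C8), so the imide-bearing carbon ends next to the methyl-bearing C10; the endo imide puts that methyl cis to the C9 acyl group, a centre that step 6 erases.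

Step 4
Reactants: 8 Diels–Alder adduct
Product: 9 methyl 5-(tert-butyldimethylsilyloxy)-2-(hydroxymethyl)-3-methylcyclohex-4-ene-1-carboxylate (8α-CO2Me; 9β-CH2OH; 10β-Me)
Conditions: LiBH4 (1.2 equiv), MeOH (1.2 equiv), THF, 0 °C
Reagents that add atoms: none
Why: Chemoselective hydride reduction of the imide (reductive removal of the auxiliary): the exocyclic imide carbonyl is more electrophilic than the methyl ester and should be reduced to the primary alcohol with release of 4; the silyl enol ether keeps C6 out of reach of the hydride.

Step 5
Reactants: 9 hydroxy ester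
Product: 10 methyl 5-(tert-butyldimethylsilyloxy)-2-[(tert-butyldimethylsilyloxy)methyl]-3-methylcyclohex-4-ene-1-carboxylate (8α-CO2Me; 9β-CH2OTBS; 10β-Me)
Conditions: TBSCl, imidazole, DMF, 0→23 °C
Reagents that add atoms: tert-butyldimethylsilyl chloride, CC(C)(C)[Si](C)(C)Cl
Why: Silyl ether formation at the primary alcohol; prompt protection keeps the C11 hydroxyl from lactonising onto the C8 ester.

Step 6
Reactants: 10 bis-silyl compound
Product: 11 methyl (1R,2S)-2-[(tert-butyldimethylsilyloxy)methyl]-3-methyl-5-oxocyclohex-3-ene-1-carboxylate (8α-CO2Me; 9β-CH2OTBS)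
Conditions: Pd(OAc)2 (1.05 equiv), MeCN, 23→40 °C
Reagents that add atoms: none
Why: Saegusa–Ito oxidation: the palladium enolate at C5 loses the C10 hydrogen, the only β-hydrogen available, by β-hydride elimination and should give the C5=C10 enone; the C10 centre of 10 is erased and C8 and C9 are untouched.

Step 7
Reactants: 12 5-bromo-2-methylpent-2-ene
Product: 13 4-methylpent-3-enylmagnesium bromide
Conditions: Mg turnings, THF, 23→45 °C
Reagents that add atoms: magnesium, [Mg]
Why: Grignard formation by insertion of magnesium into the primary C–Br bond; the remote trisubstituted alkene is inert.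

Step 8
Reactants: 11 enone; 13 4-methylpent-3-enylmagnesium bromide; 14 chlorotrimethylsilane
Product: 15 methyl (1R,2S,3R)-2-[(tert-butyldimethylsilyloxy)methyl]-3-methyl-3-(4-methylpent-3-en-1-yl)-5-(trimethylsilyloxy)cyclohex-4-ene-1-carboxylate (10β-Me; C1 chain α)
Conditions: 13 (1.6 equiv), CuBr·SMe2 (0.2 equiv), Me3SiCl (3 equiv), THF, −78 °C; Et3N, pentane, cold aq. NaHCO3
Reagents that add atoms: chlorotrimethylsilane (14), C[Si](C)(C)Cl
Why: Reagent 13 transmetallates to a homoprenyl organocopper species (monovalent copper), which forms a π-complex with enone 11 and adds at C10 to a trivalent copper β-adduct; Me3SiCl silylates the enolate oxygen as this adduct forms, which drives the otherwise slow addition to a β,β-disubstituted enone, and reductive elimination makes the C1–C10 bond and returns copper to the cycle. The closest known reaction type is the Me3SiCl-accelerated, copper-catalysed conjugate addition of Grignard reagents to 4-substituted 3-methylcyclohex-2-enones, which enter trans to the 4-substituent. No ring is closed. The one new stereocentre, C10, is controlled by C9: allylic 1,2-strain with the C10 methyl drives the C9 silyloxymethyl group pseudoaxial on the β face, and axial attack anti to this adjacent group places the chain on the α face and leaves the methyl β. The step needs diastereofacial selectivity, 1,4- over 1,2-addition and chemoselectivity for the enone over the ester; the first rests on the vicinal pseudoaxial C9 group outweighing the more remote C8 ester, the other two on catalytic copper at −78 °C. The silyl trap fixes the enol double bond at C5=C6, the position needed for the C4–C5 closure, which enolisation of the free ketone could not deliver.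

Step 9
Reactants: 15 trimethylsilyl enol ether
Product: 17 methyl (1R,2S,3R)-2-[(tert-butyldimethylsilyloxy)methyl]-5-(diethoxyphosphoryloxy)-3-methyl-3-(4-methylpent-3-en-1-yl)cyclohex-4-ene-1-carboxylate, via potassium enolate 16 (not isolated)
Conditions: KOt-Bu (1.05 equiv), THF, −20→0 °C; ClP(O)(OEt)2 (1.2 equiv), −20→0 °C
Reagents that add atoms: diethyl chlorophosphate, CCOP(=O)(Cl)OCC
Why: Regiospecific silyl-to-phosphoryl exchange (enol phosphate formation): tert-butoxide attacks silicon and frees the potassium enolate without positional equilibration, and the hard chlorophosphate reacts at oxygen. The enol phosphate is a poor base, so in step 10 the electrophile should attack the alkene and not the enol.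

Step 10
Reactants: 17 enol phosphate
Product: 19 methyl 9-[(tert-butyldimethylsilyloxy)methyl]-4,4,10-trimethyl-6-oxodecalin-8-carboxylate (cis-fused: 5β-H; 8α-CO2Me; 9β-CH2OTBS; 10β-Me), via C3-chloromercurio ketone 18 (not isolated)
Conditions: Hg(OCOCF3)2 (1.1 equiv), MeNO2, −20 °C; sat. aq. NaCl; then n-Bu3SnH (1.3 equiv), THF, 0→23 °C
Reagents that add atoms: none
Why: Mercury-mediated olefin cyclisation terminated by an enol phosphate, a known reaction type: divalent mercury adds to the C3=C4 alkene and the mercurinium ion is opened at the tertiary C4 by the enol carbon C5 (6-endo closure at the alkene, Markovnikov); the phosphoryl group is lost on aqueous work-up to give the ketone, and tin hydride replaces mercury by hydrogen through the alkyl radical. The tether sits on the α face of C10 and reaches the α face of C5, so the cis-fused ketone is the expected kinetic product; C3 is no longer a stereocentre after demercuration.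

Step 11
Reactants: 19 cis-fused ketone
Product: 20 methyl 9-[(tert-butyldimethylsilyloxy)methyl]-4,4,10-trimethyl-6-oxodecalin-8-carboxylate (trans-fused: 5α-H; 8α-CO2Me; 9β-CH2OTBS; 10β-Me)
Conditions: NaOMe (0.2 equiv), MeOH, 50 °C
Reagents that add atoms: none
Why: Base-mediated epimerisation α to a ketone: methoxide enolises towards C5 and reprotonation is under thermodynamic control, which should favour the trans-fused ketone with C4 equatorial on ring B. The C8 ester is already equatorial and C9 is not acidic.

Step 12
Reactants: 20 trans-fused silyl ether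
Product: 21 methyl 9-(hydroxymethyl)-4,4,10-trimethyl-6-oxodecalin-8-carboxylate (5α-H; 8α-CO2Me; 9β-CH2OH; 10β-Me)
Conditions: HF·pyridine, pyridine, THF, 0→23 °C
Reagents that add atoms: none
Why: Fluoride-mediated cleavage of a primary silyl ether; the buffered, weakly acidic medium avoids the alkoxide that would attack the neighbouring C8 ester, and the alcohol is oxidised without storage.

Step 13
Reactants: 21 hydroxy keto ester
Product: 22 methyl 9-formyl-4,4,10-trimethyl-6-oxodecalin-8-carboxylate (5α-H; 8α-CO2Me; 9β-CHO; 10β-Me)
Conditions: Dess–Martin periodinane, NaHCO3, CH2Cl2, 0→23 °C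
Reagents that add atoms: none
Why: Dess–Martin oxidation of the primary alcohol to the aldehyde under buffered, non-basic conditions, which should leave the α-centre C9, the ketone and the ester untouched.

Step 14
Reactants: 23 (R)-2-methylbutane-1,4-diol
Product: 24 (R)-4-hydroxy-3-methylbutyl pivalate
Conditions: PivCl (1.0 equiv), pyridine, CH2Cl2, −30 °C
Reagents that add atoms: pivaloyl chloride, CC(C)(C)C(=O)Cl
Why: Regioselective esterification: the bulky acid chloride should react faster at the unbranched C4 hydroxyl than at the β-branched C1 hydroxyl; any regioisomer is removed by chromatography.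

Step 15
Reactants: 24 (R)-4-hydroxy-3-methylbutyl pivalate
Product: 25 (R)-4-iodo-3-methylbutyl pivalate
Conditions: I2, PPh3, imidazole, CH2Cl2, 0→23 °C
Reagents that add atoms: iodine, II
Why: Appel-type iodination of the primary alcohol by SN2 displacement at CH2; the stereocentre is not involved.

Step 16
Reactants: 25 (R)-4-iodo-3-methylbutyl pivalate
Product: 26 [(R)-2-methyl-4-(pivaloyloxy)butyl]triphenylphosphonium iodide
Conditions: PPh3, MeCN, 85 °C
Reagents that add atoms: triphenylphosphine, c1ccc(cc1)P(c1ccccc1)c1ccccc1
Why: Phosphonium salt formation by SN2 quaternisation of triphenylphosphine with the primary iodide.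

Step 17
Reactants: 22 keto aldehyde; 26 phosphonium iodide
Product: 28 methyl (11Z)-6-oxo-15-(pivaloyloxy)labd-11-en-17-oate (5α-H; 8β-H; 9α-H; C13 as in 26), via phosphorus ylide 27 (not isolated)
Conditions: 26 (1.3 equiv), NaN(SiMe3)2 (1.25 equiv), THF, −78→0 °C; then 22, −78→23 °C
Reagents that add atoms: none
Why: Wittig olefination: the non-stabilised ylide should react with the aldehyde and not with the hindered C6 ketone or the esters; the Z alkene is expected, but the geometry is lost in step 18. The ylide is pre-formed with slightly less than one equivalent of base and meets 22 cold, which limits enolisation at C9, whose equatorial aldehyde is in any case the more stable epimer.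

Step 18
Reactants: 28 (11Z)-alkene
Product: 29 methyl (13S)-6-oxo-15-(pivaloyloxy)labdan-17-oate (5α-H; 8β-H; 9α-H)
Conditions: H2 (1 atm), 10% Pd/C, EtOAc, 23 °C
Reagents that add atoms: none
Why: Heterogeneous catalytic hydrogenation of the only alkene in the molecule; ketone, esters and stereocentres are not affected.

Step 19
Reactants: 29 keto diester
Product: 31 methyl (13S)-15-(pivaloyloxy)-6-(trifluoromethanesulfonyloxy)labd-6-en-17-oate (8β-H), via potassium enolate 30 (not isolated)
Conditions: KN(SiMe3)2 (1.1 equiv), THF, −78 °C; PhNTf2 (1.2 equiv), −78→0 °C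
Reagents that add atoms: N-phenylbis(trifluoromethanesulfonimide), O=S(=O)(N(c1ccccc1)S(=O)(=O)C(F)(F)F)C(F)(F)F
Why: Kinetic enolate formation and O-triflation (enol triflate synthesis): the amide base should remove a C7 hydrogen, not the C5 hydrogen shielded by two quaternary carbons nor the less acidic C8 hydrogen, and PhNTf2 traps the enolate at oxygen.

Step 20
Reactants: 31 enol triflate
Product: 32 methyl (13S)-15-(pivaloyloxy)labd-6-en-17-oate (8β-H)
Conditions: Pd(OAc)2 (5 mol %), PPh3 (10 mol %), HCO2H (2 equiv), n-Bu3N (3 equiv), DMF, 60 °C
Reagents that add atoms: none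
Why: Palladium-catalysed formate reduction of an enol triflate: oxidative addition to zerovalent palladium, exchange of triflate for formate, decarboxylation to the palladium hydride and reductive elimination should give the C6=C7 alkene.

Step 21
Reactants: 32 β,γ-unsaturated ester
Product: 34 (13S)-15-hydroxylabd-7-en-17-oic acid, via conjugated methyl ester 33 (not isolated)
Conditions: NaOMe (0.3 equiv), MeOH, 60 °C; then KOH, H2O, 80 °C; HCl to pH 2
Reagents that add atoms: water, O
Why: Base-mediated alkene conjugation followed by saponification: methoxide removes the C8 hydrogen (α to the ester and allylic), and thermodynamic reprotonation of the dienolate at C6 should give the conjugated C7=C8 ester; C9 is not acidic in either isomer and keeps its configuration. Aqueous KOH then hydrolyses the methyl ester and the pivalate.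

Step 22
Reactants: 34 hydroxy acid
Product: 35 (5S,9R,10S,13S)-15-acetoxylabd-7-en-17-oic acid
Conditions: Ac2O, pyridine, DMAP (cat.), CH2Cl2, 0→23 °C; aqueous work-up
Reagents that add atoms: acetic anhydride, CC(=O)OC(C)=O
Why: Esterification of the primary alcohol with Ac2O and DMAP; any mixed anhydride formed at the carboxylic acid is hydrolysed in the aqueous work-up, which should leave the free acid.

## Compound list

1 | (E)-pent-3-en-2-one | C/C=C/C(C)=O | starting material
2 | (E)-2-(tert-butyldimethylsilyloxy)penta-1,3-diene | C=C(O[Si](C)(C)C(C)(C)C)/C=C/C | intermediate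
3 | monomethyl fumarate | COC(=O)/C=C/C(=O)O | starting material
4 | (R)-4-benzyloxazolidin-2-one | O=C1N[C@H](Cc2ccccc2)CO1 | starting material
5 | methyl (E)-4-chloro-4-oxobut-2-enoate (methyl fumaroyl chloride) | COC(=O)/C=C/C(Cl)=O | intermediate (not isolated)
6 | N-lithio (R)-4-benzyloxazolidin-2-one | [Li]N1[C@H](Cc2ccccc2)COC1=O | intermediate (not isolated)
7 | methyl (E)-4-[(4R)-4-benzyl-2-oxooxazolidin-3-yl]-4-oxobut-2-enoate | COC(=O)/C=C/C(=O)N1[C@H](Cc2ccccc2)COC1=O | intermediate
8 | methyl 2-[(4R)-4-benzyl-2-oxooxazolidine-3-carbonyl]-5-(tert-butyldimethylsilyloxy)-3-methylcyclohex-4-ene-1-carboxylate (8α-CO2Me, 9β-acyl, 10β-Me) | CC(C)(C)[Si](C)(C)OC1=C[C@@H](C)[C@@H](C(=O)N2[C@H](Cc3ccccc3)COC2=O)[C@H](C(=O)OC)C1 | intermediate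
9 | methyl 5-(tert-butyldimethylsilyloxy)-2-(hydroxymethyl)-3-methylcyclohex-4-ene-1-carboxylate (8α-CO2Me, 9β-CH2OH, 10β-Me) | CC(C)(C)[Si](C)(C)OC1=C[C@@H](C)[C@@H](CO)[C@H](C(=O)OC)C1 | intermediate
10 | methyl 5-(tert-butyldimethylsilyloxy)-2-[(tert-butyldimethylsilyloxy)methyl]-3-methylcyclohex-4-ene-1-carboxylate (8α-CO2Me, 9β-CH2OTBS, 10β-Me) | CC(C)(C)[Si](C)(C)OC1=C[C@@H](C)[C@@H](CO[Si](C)(C)C(C)(C)C)[C@H](C(=O)OC)C1 | intermediate
11 | methyl (1R,2S)-2-[(tert-butyldimethylsilyloxy)methyl]-3-methyl-5-oxocyclohex-3-ene-1-carboxylate | O=C1C=C(C)[C@@H](CO[Si](C)(C)C(C)(C)C)[C@H](C(=O)OC)C1 | intermediate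
12 | 5-bromo-2-methylpent-2-ene | CC(C)=CCCBr | starting material
13 | 4-methylpent-3-enylmagnesium bromide | CC(C)=CCC[Mg]Br | intermediate
14 | chlorotrimethylsilane | C[Si](C)(C)Cl | starting material
15 | methyl (1R,2S,3R)-2-[(tert-butyldimethylsilyloxy)methyl]-3-methyl-3-(4-methylpent-3-en-1-yl)-5-(trimethylsilyloxy)cyclohex-4-ene-1-carboxylate | C[Si](C)(C)OC1=C[C@](C)(CCC=C(C)C)[C@@H](CO[Si](C)(C)C(C)(C)C)[C@H](C(=O)OC)C1 | intermediate
16 | potassium C5=C6 enolate corresponding to 15 | [K+].[O-]C1=C[C@](C)(CCC=C(C)C)[C@@H](CO[Si](C)(C)C(C)(C)C)[C@H](C(=O)OC)C1 | intermediate (not isolated)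
17 | methyl (1R,2S,3R)-2-[(tert-butyldimethylsilyloxy)methyl]-5-(diethoxyphosphoryloxy)-3-methyl-3-(4-methylpent-3-en-1-yl)cyclohex-4-ene-1-carboxylate | CCOP(=O)(OCC)OC1=C[C@](C)(CCC=C(C)C)[C@@H](CO[Si](C)(C)C(C)(C)C)[C@H](C(=O)OC)C1 | intermediate
18 | methyl 3-(chloromercurio)-9-[(tert-butyldimethylsilyloxy)methyl]-4,4,10-trimethyl-6-oxodecalin-8-carboxylate (5β-H; C3 epimers, centre erased in the same step) | CC(C)(C)[Si](C)(C)OC[C@H]1[C@H](C(=O)OC)CC(=O)[C@@H]2C(C)(C)C([Hg]Cl)CC[C@]12C | intermediate (not isolated)
19 | methyl 9-[(tert-butyldimethylsilyloxy)methyl]-4,4,10-trimethyl-6-oxodecalin-8-carboxylate, cis-fused (5β-H, 8α-CO2Me, 9β-CH2OTBS, 10β-Me) | CC(C)(C)[Si](C)(C)OC[C@H]1[C@H](C(=O)OC)CC(=O)[C@@H]2C(C)(C)CCC[C@]12C | intermediate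
20 | methyl 9-[(tert-butyldimethylsilyloxy)methyl]-4,4,10-trimethyl-6-oxodecalin-8-carboxylate, trans-fused (5α-H, 8α-CO2Me, 9β-CH2OTBS, 10β-Me) | CC(C)(C)[Si](C)(C)OC[C@H]1[C@H](C(=O)OC)CC(=O)[C@H]2C(C)(C)CCC[C@]12C | intermediate
21 | methyl 9-(hydroxymethyl)-4,4,10-trimethyl-6-oxodecalin-8-carboxylate (5α-H, 8α-CO2Me, 9β-CH2OH, 10β-Me) | OC[C@H]1[C@H](C(=O)OC)CC(=O)[C@H]2C(C)(C)CCC[C@]12C | intermediate
22 | methyl 9-formyl-4,4,10-trimethyl-6-oxodecalin-8-carboxylate (5α-H, 8α-CO2Me, 9β-CHO, 10β-Me) | O=C[C@H]1[C@H](C(=O)OC)CC(=O)[C@H]2C(C)(C)CCC[C@]12C | intermediate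
23 | (R)-2-methylbutane-1,4-diol | OCC[C@@H](C)CO | starting material
24 | (R)-4-hydroxy-3-methylbutyl pivalate | CC(C)(C)C(=O)OCC[C@@H](C)CO | intermediate
25 | (R)-4-iodo-3-methylbutyl pivalate | CC(C)(C)C(=O)OCC[C@@H](C)CI | intermediate
26 | [(R)-2-methyl-4-(pivaloyloxy)butyl]triphenylphosphonium iodide | CC(C)(C)C(=O)OCC[C@@H](C)C[P+](c1ccccc1)(c1ccccc1)c1ccccc1.[I-] | intermediate
27 | [(R)-2-methyl-4-(pivaloyloxy)butylidene]triphenylphosphorane | CC(C)(C)C(=O)OCC[C@@H](C)C=P(c1ccccc1)(c1ccccc1)c1ccccc1 | intermediate (not isolated)
28 | methyl (11Z)-6-oxo-15-(pivaloyloxy)labd-11-en-17-oate (5α-H, 8β-H, 9α-H) | CC(C)(C)C(=O)OCC[C@@H](C)/C=C\[C@H]1[C@H](C(=O)OC)CC(=O)[C@H]2C(C)(C)CCC[C@]12C | intermediate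
29 | methyl (13S)-6-oxo-15-(pivaloyloxy)labdan-17-oate (5α-H, 8β-H, 9α-H) | CC(C)(C)C(=O)OCC[C@@H](C)CC[C@H]1[C@H](C(=O)OC)CC(=O)[C@H]2C(C)(C)CCC[C@]12C | intermediate
30 | potassium C6=C7 enolate of 29 | CC(C)(C)C(=O)OCC[C@@H](C)CC[C@H]1[C@H](C(=O)OC)C=C([O-])[C@H]2C(C)(C)CCC[C@]12C.[K+] | intermediate (not isolated)
31 | methyl (13S)-15-(pivaloyloxy)-6-(trifluoromethanesulfonyloxy)labd-6-en-17-oate (8β-H) | CC(C)(C)C(=O)OCC[C@@H](C)CC[C@H]1[C@H](C(=O)OC)C=C(OS(=O)(=O)C(F)(F)F)[C@H]2C(C)(C)CCC[C@]12C | intermediate
32 | methyl (13S)-15-(pivaloyloxy)labd-6-en-17-oate (8β-H) | CC(C)(C)C(=O)OCC[C@@H](C)CC[C@H]1[C@H](C(=O)OC)C=C[C@H]2C(C)(C)CCC[C@]12C | intermediate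
33 | methyl (13S)-15-(pivaloyloxy)labd-7-en-17-oate | CC(C)(C)C(=O)OCC[C@@H](C)CC[C@H]1C(C(=O)OC)=CC[C@H]2C(C)(C)CCC[C@]12C | intermediate (not isolated)
34 | (13S)-15-hydroxylabd-7-en-17-oic acid | OCC[C@@H](C)CC[C@H]1C(C(=O)O)=CC[C@H]2C(C)(C)CCC[C@]12C | intermediate
35 | (5S,9R,10S,13S)-15-acetoxylabd-7-en-17-oic acid | CC(=O)OCC[C@@H](C)CC[C@H]1C(C(=O)O)=CC[C@H]2C(C)(C)CCC[C@]12C | target

## Step count and least certain steps

Total step count: 22. Longest linear sequence: 17 steps (steps 1, 3–6, 8–13 and 17–22).

**Step 8 (key step).** The most likely failure is erosion or reversal of facial selectivity at C10. In the half-chair that relieves the strain between the C10 methyl and the C9 group, the trans C8 ester is axial on the very face the chain must use. A competing half-chair with both groups equatorial would send the chain cis to C11.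

The fallback sets out from imide 7 and returns at 15 by exchanging the roles of the two C10 substituents. Wittig reaction of 5-methylhex-4-enal with 1-(triphenylphosphoranylidene)propan-2-one would give (E)-8-methylnona-3,7-dien-2-one F1, which is silylated as in step 1 to the silyloxydiene F2. Cycloaddition with 7 under the conditions of step 3 would give the chain-bearing adduct F3. This is carried through LiBH4 reduction to the alcohol F4, silylation to the bis-silyl compound F5 and Saegusa–Ito oxidation to the chain-bearing enone F6. MeMgBr with catalytic CuBr·SMe2 and Me3SiCl then delivers the methyl group to C10. If the nucleophile prefers the face anti to the C8 ester, that face is β, and the product is 15.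

**Step 10.** The most likely failure is that the mercurinium ion is captured by adventitious water or loses a proton before the hindered C4–C5 bond forms, since the enol phosphate is a weak nucleophile and the bond joins a quaternary carbon to a carbon next to C10.

The fallback sets out from 17 and returns at 19 by generating the cation through ionisation instead of mercuration. Dry HCl in CH2Cl2 at −40 °C should add to the trisubstituted alkene, with the enol phosphate inert, to give the tertiary chloride F7. SnCl4 at −78 °C then ionises it, and capture of the tertiary cation by the enol phosphate carbon (SN1 tert-alkylation of an enol derivative) gives 19 without organomercury intermediates.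

**Step 4.** The most likely failure is loss of chemoselectivity: lactonisation of the alkoxyborate onto the trans C8 ester followed by reduction of the lactone, or direct reduction of the methyl ester.

The fallback sets out from 8 and returns at 9 by separating cleavage from reduction. LiOH with H2O2 in aqueous THF at 0 °C removes the auxiliary to give the carboxylic acid F8. Activation as the mixed anhydride with isobutyl chloroformate and N-methylmorpholine, followed by NaBH4, reduces the anhydride but neither the methyl ester nor the silyl enol ether, and gives 9.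

**Step 17.** The most likely failure is enolisation of the hindered aldehyde by the basic ylide, which returns 22 or epimerises C9, in competition with slow addition at a carbonyl next to the quaternary C10.

The fallback sets out from 25 and 22 and returns at 29 by a Julia–Kocienski olefination. Displacement of the iodide of 25 with 1-phenyl-1H-tetrazole-5-thiol and K2CO3 gives the tetrazolyl sulfide F9, and oxidation with H2O2 and (NH4)6Mo7O24 gives the sulfone F10. Deprotonation with KN(SiMe3)2 and addition to 22 should give the (11E)-alkene F11, and hydrogenation as in step 18 gives 29.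

## Further compounds

F1 | step 8 | (E)-8-methylnona-3,7-dien-2-one | CC(=O)/C=C/CCC=C(C)C
F2 | step 8 | (E)-2-(tert-butyldimethylsilyloxy)-8-methylnona-1,3,7-triene | C=C(O[Si](C)(C)C(C)(C)C)/C=C/CCC=C(C)C
F3 | step 8 | methyl 2-[(4R)-4-benzyl-2-oxooxazolidine-3-carbonyl]-5-(tert-butyldimethylsilyloxy)-3-(4-methylpent-3-en-1-yl)cyclohex-4-ene-1-carboxylate (8α-CO2Me, 9β-acyl, 10β-chain) | CC(C)(C)[Si](C)(C)OC1=C[C@@H](CCC=C(C)C)[C@@H](C(=O)N2[C@H](Cc3ccccc3)COC2=O)[C@H](C(=O)OC)C1
F4 | step 8 | methyl 5-(tert-butyldimethylsilyloxy)-2-(hydroxymethyl)-3-(4-methylpent-3-en-1-yl)cyclohex-4-ene-1-carboxylate (8α-CO2Me, 9β-CH2OH, 10β-chain) | CC(C)(C)[Si](C)(C)OC1=C[C@@H](CCC=C(C)C)[C@@H](CO)[C@H](C(=O)OC)C1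
F5 | step 8 | methyl 5-(tert-butyldimethylsilyloxy)-2-[(tert-butyldimethylsilyloxy)methyl]-3-(4-methylpent-3-en-1-yl)cyclohex-4-ene-1-carboxylate (8α-CO2Me, 9β-CH2OTBS, 10β-chain) | CC(C)(C)[Si](C)(C)OC1=C[C@@H](CCC=C(C)C)[C@@H](CO[Si](C)(C)C(C)(C)C)[C@H](C(=O)OC)C1
F6 | step 8 | methyl (1R,2S)-2-[(tert-butyldimethylsilyloxy)methyl]-3-(4-methylpent-3-en-1-yl)-5-oxocyclohex-3-ene-1-carboxylate | O=C1C=C(CCC=C(C)C)[C@@H](CO[Si](C)(C)C(C)(C)C)[C@H](C(=O)OC)C1
F7 | step 10 | methyl (1R,2S,3R)-2-[(tert-butyldimethylsilyloxy)methyl]-3-(4-chloro-4-methylpentyl)-5-(diethoxyphosphoryloxy)-3-methylcyclohex-4-ene-1-carboxylate | CCOP(=O)(OCC)OC1=C[C@](C)(CCCC(C)(C)Cl)[C@@H](CO[Si](C)(C)C(C)(C)C)[C@H](C(=O)OC)C1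
F8 | step 4 | 4-(tert-butyldimethylsilyloxy)-6-(methoxycarbonyl)-2-methylcyclohex-3-ene-1-carboxylic acid (8α-CO2Me, 9β-CO2H, 10β-Me) | CC(C)(C)[Si](C)(C)OC1=C[C@@H](C)[C@@H](C(=O)O)[C@H](C(=O)OC)C1
F9 | step 17 | (R)-3-methyl-4-[(1-phenyl-1H-tetrazol-5-yl)sulfanyl]butyl pivalate | CC(C)(C)C(=O)OCC[C@@H](C)CSc1nnnn1-c1ccccc1
F10 | step 17 | (R)-3-methyl-4-[(1-phenyl-1H-tetrazol-5-yl)sulfonyl]butyl pivalate | CC(C)(C)C(=O)OCC[C@@H](C)CS(=O)(=O)c1nnnn1-c1ccccc1
F11 | step 17 | methyl (11E)-6-oxo-15-(pivaloyloxy)labd-11-en-17-oate (5α-H, 8β-H, 9α-H) | CC(C)(C)C(=O)OCC[C@@H](C)/C=C/[C@H]1[C@H](C(=O)OC)CC(=O)[C@H]2C(C)(C)CCC[C@]12C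
A1 | alternative 1 | (2E,8E,10E)-12-(4-methoxybenzyloxy)-3,7,7-trimethyldodeca-2,8,10-trienal | O=C/C=C(C)/CCCC(C)(C)/C=C/C=C/COCc1ccc(OC)cc1
A2 | alternative 1 | trans-fused 4,4,10-trimethyloctal-6-ene with 9β-formyl and 8β-(4-methoxybenzyloxymethyl) groups (5α-H, 10β-Me) | O=C[C@H]1[C@@H](COCc3ccc(OC)cc3)C=C[C@H]2C(C)(C)CCC[C@]12C
A3 | alternative 2 | 11-nordrim-8-en-7β-ol (5α-H, 10β-Me) | O[C@H]1C[C@H]2C(C)(C)CCC[C@]2(C)C=C1C
A4 | alternative 2 | ethyl 2-(4,4,8,10-tetramethyloctal-7-en-9-yl)acetate (5α-H, 9α-H, 10β-Me) | CCOC(=O)C[C@H]1C(C)=CC[C@H]2C(C)(C)CCC[C@]12C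
A5 | alternative 3 | (2,6,6-trimethylcyclohex-1-en-1-yl)methyl (5S)-7-(tert-butyldimethylsilyloxy)-5-methylheptanoate | CC(C)(C)[Si](C)(C)OCC[C@@H](C)CCCC(=O)OCC1=C(C)CCCC1(C)C
A6 | alternative 3 | (5S)-7-(tert-butyldimethylsilyloxy)-5-methyl-2-(1,3,3-trimethyl-2-methylidenecyclohexyl)heptanoic acid (C9 and C10 as in 35) | CC(C)(C)[Si](C)(C)OCC[C@@H](C)CC[C@@H](C(=O)O)[C@@]1(C)CCCC(C)(C)C1=C
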